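The numbers in the tables were generated by integration with constants of no real substance, and the scatter is random.

Time is the first question for this flask. The south-west run, which is the flask itself followed so far, stands level from 8.00 min to 30.0 min, while the west run, with twice the partner, loses bis adduct in its first minutes.

| flask | substrate | partner | remark | time |
|---|---|---|---|---|
| south-west | 0.050 M | 1.1 equiv | the very flask that is asked about, followed so far |  |
| west | 0.050 M | 2.2 equiv | run made earlier |  |
| flask | 0.050 M | 1.10 equiv |  | 40 min |

- south-west (time / min: bis adduct / %, substrate / %): 8.00: 20, 30; 15.0: 21, 28; 25.0: 19, 30; 30.0: 20, 30
- west (time / min: bis adduct / %, substrate / %): 1.00: 53, 1; 2.00: 47, 1; 3.00: 42, 3; 4.00: 42, 0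

(each reading ± 1.5 percentage points)

- bis adduct that was removed still counts
- what may be going on: substrate + partner -> mono adduct; partner + mono adduct -> bis adduct; bis adduct <-> isomer of the product; partner + bis adduct -> over-reaction product
- additions bring no volume worth counting

- dawn: change nothing and wait 40 min more
- autumn: at 40 min take out 90% of the bis adduct then present, then wait 40 min
- midnight: at 40 min add partner, 100% of the amount charged, then wait 40 min
- spring: at 40 min add substrate, 50.0% of the amount charged, then wait 40 min

* bis adduct, in percent of the substrate first charged, at 40 min
* what to do for the largest gain in bis adduct; "none" if nothing gains more than 2 percentage points (dawn / autumn / midnight / spring / none)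
* bis adduct present, with what was taken out counted in, in percent of the substrate first charged, after dawn
* bis adduct present, with what was taken out counted in, in percent of the substrate first charged, after midnight

Two chemists dispute it. The first holds to the clock: the west run fell 11 percentage points by 4.00 min, and the wait after midnight is ten times that span, so added partner may give a peak that has faded by the end.

The second, whom I follow, counts charges. In the south-west run 1.1 equiv of partner met substrate that stays at 30%, which leaves 40.0% of the substrate charged as the second-addition budget, partner charged less substrate consumed. It pays for free partner, one unit per bis adduct or isomer of the product, and two per over-reaction product.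

The west budget is 120%. If mono adduct is used up and free partner is near zero, that means 20.0% over-reaction product and 80.0% bis adduct plus isomer. The last reading then puts the bis share at 0.525. Applied to the south-west budget, with over-reaction product neglected, this gives 21.0% bis adduct, close to the readings.

Dawn and spring add no partner, so I expect no gain. Midnight, with the substrate consumed, raises the budget to 120%, which gives 42.0%. That gain of 21 points exceeds the 9 points I reckon for autumn, where the isomer of the product refills bis adduct to the same share after the removal.

The forecast gives 20% (19% to 21%), 20% after dawn (18.5% to 21%) and 41% after midnight (35% to 45%), slightly under my count, and it chooses midnight because “total partner matches the west run”.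

The flask gives 20.3% at 40 min and 20.3% after dawn. Midnight gives 42.1%, and its gain of 22 points beats every other option.

    substrate + partner → mono adduct (k = 2.80 M⁻¹ s⁻¹)
    partner + mono adduct → bis adduct (k = 3.50 M⁻¹ s⁻¹)
    bis adduct ⇌ isomer of the product (K = 0.800, k = 0.00770 s⁻¹)
    partner + bis adduct → over-reaction product (k = 0.300 M⁻¹ s⁻¹)

In this flask the step from partner and mono adduct to bis adduct had 100% of its turnover up to 40 min behind it by 4.00 min, with free partner, the limiting reagent, at 0% of its charge. The step to the isomer of the product had >99.9% of its turnover up to 40 min behind it by 8.00 min; those first minutes are the region of the first chemist's clock, and bis adduct stands at 20.3% at 400 min. At 40 min this flask holds 40.3% of the substrate charged in bis adduct and isomer of the product, counting two units per over-reaction product, against the budget of 40.0% read from the runs. A neighbour flask with 4.40 equiv of partner, its substrate consumed, has a budget of 340%; with >99.9% over-reaction product at two units per substrate, that leaves 31.8% of its partner charge free, and at 40.0 min it holds 31.8%.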